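**Strategy.** The flavone is cut at the pyranone (ring C) into a prenylated ring A acetophenone and a ring B benzoate that already holds the dimethylpyran. The route rests on making that pyran in one operation: an aryne spanning C4'–C5' of ring B takes up 3-methyl-2-butenal across its carbonyl, setting C4'–O and C5'–C, and the resulting ortho-quinone methide closes the O–CMe2 bond. The step exploits the ortho relationship of pyran oxygen (C4') and pyran carbon (C5') and the adjacent C3' oxygen, which is carried as a boryl group to steer the oxygen terminus onto C4'. The precursor is a benzoate with Bpin at C3', triflate at C4' and trimethylsilyl at C5'.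

Key step: step 4

Remark: primed locants refer to ring B of the flavone (C1' bonded to C2 of the pyranone). The target has no stereocenter; benzoxete 10 would form as a racemate and its only stereocenter vanishes on ring opening. The aryne precursor keeps Bpin and the methyl ester: Bpin tolerates anhydrous fluoride and oxidises cleanly, and the ester para to C4' reinforces the wanted orientation.

**Step 1**
Reactants: 1 methyl 4-hydroxybenzoate
Product: 2 methyl 4-hydroxy-3,5-diiodobenzoate
Conditions: NIS (2.2 equiv), TFA (cat.), MeCN, rt → 40 °C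
Reagents that add atoms: N-iodosuccinimide, O=C1CCC(=O)N1I
Why: Electrophilic aromatic iodination, in which the hydroxyl group activates both ortho positions and the para position is blocked by the ester, so the two iodines should enter at C3 and C5.

**Step 2**
Reactants: 2 methyl 4-hydroxy-3,5-diiodobenzoate
Product: 5 methyl 3-iodo-4-(trifluoromethanesulfonyloxy)-5-(trimethylsilyl)benzoate, via trimethylsilyl ether 3 (not isolated), via lithium phenoxide 4 (not isolated)
Conditions: HMDS, THF, reflux, then evaporate; n-BuLi (1.0 equiv, slow addition), THF, −100 °C; Tf2O, −100 °C → 0 °C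
Reagents that add atoms: hexamethyldisilazane, C[Si](C)(C)N[Si](C)(C)C; trifluoromethanesulfonic anhydride, O=S(=O)(OS(=O)(=O)C(F)(F)F)C(F)(F)F
Why: O-silylation, then iodine–lithium exchange (which at −100 °C should outrun addition to the methyl ester) triggers a retro-Brook 1,3 O→C silyl shift to phenoxide 4, which triflic anhydride caps in the same flask, and one equivalent of n-BuLi leaves the second iodide in place.

**Step 3**
Reactants: 5 methyl 3-iodo-4-(trifluoromethanesulfonyloxy)-5-(trimethylsilyl)benzoate; 6 bis(pinacolato)diboron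
Product: 7 methyl 3-(4,4,5,5-tetramethyl-1,3,2-dioxaborolan-2-yl)-4-(trifluoromethanesulfonyloxy)-5-(trimethylsilyl)benzoate
Conditions: PdCl2(dppf) (5 mol %), KOAc (3 equiv), 1,4-dioxane, 80 °C
Reagents that add atoms: none
Why: Miyaura borylation, in which zerovalent palladium should insert into the C–I bond far faster than into the doubly ortho-substituted C–OTf bond, while the weak base KOAc neither triggers the silyl triflate nor promotes Suzuki homocoupling.

**Step 4**
Reactants: 7 methyl 3-(4,4,5,5-tetramethyl-1,3,2-dioxaborolan-2-yl)-4-(trifluoromethanesulfonyloxy)-5-(trimethylsilyl)benzoate; 8 3-methyl-2-butenal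
Product: 12 methyl 2,2-dimethyl-8-(4,4,5,5-tetramethyl-1,3,2-dioxaborolan-2-yl)-2H-chromene-6-carboxylate, via aryne 9 (not isolated), via benzoxete 10 (not isolated), via ortho-quinone methide 11 (not isolated)
Conditions: CsF (3 equiv), 8 (5 equiv), dry MeCN, rt, slow addition of 7
Reagents that add atoms: none
Why: Proposed new method: fluoride strips the trimethylsilyl group, triflate leaves and aryne 9 (C4'≡C5') is attacked at C4' by the carbonyl oxygen of 8; the C5' aryl anion collapses onto the carbonyl carbon to give benzoxete 10 (net [2+2]), whose four-electron conrotatory opening yields ortho-quinone methide 11. The six-membered pyran then closes by a thermal disrotatory oxa-6π electrocyclisation that forms the O–CMe2 bond and restores aromaticity (an E-configured methide would first have to rotate about its polarised exocyclic bond). The closest known reaction types are the aryne–enal annulation to 2H-chromenes and the ortho-selective addition of nucleophiles to 3-borylarynes; running the first under the regiocontrol of the second is new. The step needs regioselectivity (oxygen on C4', carbon on C5'), and three substrate features point the same way: the electropositive boron on C3' (more so once fluoride has bound to it) makes C4' the electrophilic aryne terminus, B···O=C coordination delivers the oxygen next to boron, and the ester para to C4' stabilises the developing C5' anion inductively. It also needs chemoselectivity between the two triggers, which the far faster Si–F than B–F-driven triflate loss should provide, so that boron survives. No stereocenter is created, since the benzoxete carbon becomes sp2 in 11 and the product is achiral.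

**Step 5**
Reactants: 12 methyl 2,2-dimethyl-8-(4,4,5,5-tetramethyl-1,3,2-dioxaborolan-2-yl)-2H-chromene-6-carboxylate
Product: 13 methyl 8-hydroxy-2,2-dimethyl-2H-chromene-6-carboxylate
Conditions: NaBO3·4H2O (3 equiv), THF/H2O (1:1), rt
Reagents that add atoms: sodium perborate, [Na+].[O-]OB=O
Why: Oxidation of the aryl boronate by perborate proceeds through 1,2-aryl migration from boron to oxygen at the same carbon, under conditions mild enough for the methyl ester and the chromene double bond.

**Step 6**
Reactants: 13 methyl 8-hydroxy-2,2-dimethyl-2H-chromene-6-carboxylate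
Product: 14 methyl 8-(methoxymethoxy)-2,2-dimethyl-2H-chromene-6-carboxylate
Conditions: MOMCl, i-Pr2NEt, CH2Cl2, 0 °C → rt
Reagents that add atoms: chloromethyl methyl ether, COCCl
Why: O-Alkylation of the phenol with chloromethyl methyl ether (MOM protection) gives an acetal ether that withstands the basic steps ahead.

**Step 7**
Reactants: 14 methyl 8-(methoxymethoxy)-2,2-dimethyl-2H-chromene-6-carboxylate
Product: 15 8-(methoxymethoxy)-2,2-dimethyl-2H-chromene-6-carboxylic acid
Conditions: LiOH·H2O, THF/MeOH/H2O, rt; then 1 M HCl to pH 4, 0 °C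
Reagents that add atoms: lithium hydroxide, [Li+].[OH-]
Why: Ester saponification with hydroxide, to which the MOM ether and the chromene are inert, followed by a cold, mild acidification that keeps the acetal.

**Step 8**
Reactants: 16 2,4,6-trihydroxyacetophenone; 17 1-bromo-3-methylbut-2-ene (prenyl bromide)
Product: 18 1-[2,4,6-trihydroxy-3-(3-methylbut-2-en-1-yl)phenyl]ethan-1-one
Conditions: DBU (1.1 equiv), THF, 0 °C → rt
Reagents that add atoms: none
Why: C-Alkylation of the ambident phloroglucinol-type phenoxide with an allylic bromide, where the two free ring positions are equivalent, so mono-prenylation can give only one constitution.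

**Step 9**
Reactants: 18 1-[2,4,6-trihydroxy-3-(3-methylbut-2-en-1-yl)phenyl]ethan-1-one
Product: 19 1-[2-hydroxy-4,6-bis(methoxymethoxy)-3-(3-methylbut-2-en-1-yl)phenyl]ethan-1-one
Conditions: MOMCl (2.2 equiv), i-Pr2NEt, CH2Cl2, 0 °C → rt
Reagents that add atoms: chloromethyl methyl ether, COCCl
Why: Site-selective O-alkylation (MOM protection), in which the non-chelated C4 hydroxyl and the less hindered C6 hydroxyl should react while the hydroxyl wedged between acetyl and prenyl groups, held in the carbonyl chelate by the buttressing prenyl group, stays free.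

**Step 10**
Reactants: 15 8-(methoxymethoxy)-2,2-dimethyl-2H-chromene-6-carboxylic acid; 19 1-[2-hydroxy-4,6-bis(methoxymethoxy)-3-(3-methylbut-2-en-1-yl)phenyl]ethan-1-one
Product: 20 2-acetyl-3,5-bis(methoxymethoxy)-6-(3-methylbut-2-en-1-yl)phenyl 8-(methoxymethoxy)-2,2-dimethyl-2H-chromene-6-carboxylate
Conditions: DCC, DMAP, CH2Cl2, rt
Reagents that add atoms: none
Why: Steglich esterification, in which the DMAP-derived acylpyridinium is electrophilic enough to acylate the hindered, hydrogen-bonded phenol.

**Step 11**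
Reactants: 20 2-acetyl-3,5-bis(methoxymethoxy)-6-(3-methylbut-2-en-1-yl)phenyl 8-(methoxymethoxy)-2,2-dimethyl-2H-chromene-6-carboxylate
Product: 21 1-[2-hydroxy-4,6-bis(methoxymethoxy)-3-(3-methylbut-2-en-1-yl)phenyl]-3-[8-(methoxymethoxy)-2,2-dimethyl-2H-chromen-6-yl]propane-1,3-dione
Conditions: LiN(SiMe3)2 (2.5 equiv), THF, −78 → 0 °C; AcOH quench
Reagents that add atoms: none
Why: Baker–Venkataraman rearrangement, in which the methyl ketone enolate attacks the neighbouring aryl ester intramolecularly and the acyl group moves from oxygen to carbon, releasing the phenoxide beside the prenyl group.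

**Step 12**
Reactants: 21 1-[2-hydroxy-4,6-bis(methoxymethoxy)-3-(3-methylbut-2-en-1-yl)phenyl]-3-[8-(methoxymethoxy)-2,2-dimethyl-2H-chromen-6-yl]propane-1,3-dione
Product: 23 5,7-dihydroxy-2-(8-hydroxy-2,2-dimethyl-2H-chromen-6-yl)-8-(3-methylbut-2-en-1-yl)-4H-chromen-4-one, via tris-MOM flavone 22 (not isolated)
Conditions: 3 M aq. HCl/MeOH (1:5), rt, then 50 °C
Reagents that add atoms: none
Why: Acid-catalysed cyclodehydration, in which the only free phenol (the one beside the prenyl group) should form the hemiketal and lose water to flavone 22 before the acetals are touched, fixing the prenyl group at C8, after which methanolysis of the three MOM acetals releases the target.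

**Compound list**
1 | methyl 4-hydroxybenzoate | COC(=O)c1ccc(O)cc1 | starting material
2 | methyl 4-hydroxy-3,5-diiodobenzoate | COC(=O)c1cc(I)c(O)c(I)c1 | intermediate
3 | methyl 3,5-diiodo-4-(trimethylsilyloxy)benzoate (not isolated) | COC(=O)c1cc(I)c(O[Si](C)(C)C)c(I)c1 | intermediate
4 | lithium 2-iodo-4-(methoxycarbonyl)-6-(trimethylsilyl)phenoxide (not isolated) | COC(=O)c1cc(I)c([O-])c([Si](C)(C)C)c1.[Li+] | intermediate
5 | methyl 3-iodo-4-(trifluoromethanesulfonyloxy)-5-(trimethylsilyl)benzoate | COC(=O)c1cc(I)c(OS(=O)(=O)C(F)(F)F)c([Si](C)(C)C)c1 | intermediate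
6 | bis(pinacolato)diboron | CC1(C)OB(B2OC(C)(C)C(C)(C)O2)OC1(C)C | starting material
7 | methyl 3-(4,4,5,5-tetramethyl-1,3,2-dioxaborolan-2-yl)-4-(trifluoromethanesulfonyloxy)-5-(trimethylsilyl)benzoate | COC(=O)c1cc(B2OC(C)(C)C(C)(C)O2)c(OS(=O)(=O)C(F)(F)F)c([Si](C)(C)C)c1 | intermediate
8 | 3-methyl-2-butenal | CC(C)=CC=O | starting material
9 | methyl 3-(4,4,5,5-tetramethyl-1,3,2-dioxaborolan-2-yl)-4,5-didehydrobenzoate (aryne, not isolated) | COC(=O)C1=CC#CC(B2OC(C)(C)C(C)(C)O2)=C1 | intermediate
10 | methyl 2-(2-methylprop-1-en-1-yl)-6-(4,4,5,5-tetramethyl-1,3,2-dioxaborolan-2-yl)-2H-benzo[b]oxete-4-carboxylate (racemic, not isolated) | COC(=O)c1cc(B2OC(C)(C)C(C)(C)O2)c2OC(C=C(C)C)c2c1 | intermediate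
11 | methyl (3Z)-3-(3-methylbut-2-en-1-ylidene)-4-oxo-5-(4,4,5,5-tetramethyl-1,3,2-dioxaborolan-2-yl)cyclohexa-1,5-diene-1-carboxylate (ortho-quinone methide, not isolated) | COC(=O)C1=C/C(=C/C=C(C)C)C(=O)C(B2OC(C)(C)C(C)(C)O2)=C1 | intermediate
12 | methyl 2,2-dimethyl-8-(4,4,5,5-tetramethyl-1,3,2-dioxaborolan-2-yl)-2H-chromene-6-carboxylate | COC(=O)c1cc(B2OC(C)(C)C(C)(C)O2)c2c(c1)C=CC(C)(C)O2 | intermediate
13 | methyl 8-hydroxy-2,2-dimethyl-2H-chromene-6-carboxylate | COC(=O)c1cc(O)c2c(c1)C=CC(C)(C)O2 | intermediate
14 | methyl 8-(methoxymethoxy)-2,2-dimethyl-2H-chromene-6-carboxylate | COC(=O)c1cc(OCOC)c2c(c1)C=CC(C)(C)O2 | intermediate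
15 | 8-(methoxymethoxy)-2,2-dimethyl-2H-chromene-6-carboxylic acid | OC(=O)c1cc(OCOC)c2c(c1)C=CC(C)(C)O2 | intermediate
16 | 2,4,6-trihydroxyacetophenone | CC(=O)c1c(O)cc(O)cc1O | starting material
17 | 1-bromo-3-methylbut-2-ene | CC(C)=CCBr | starting material
18 | 1-[2,4,6-trihydroxy-3-(3-methylbut-2-en-1-yl)phenyl]ethan-1-one | CC(=O)c1c(O)cc(O)c(CC=C(C)C)c1O | intermediate
19 | 1-[2-hydroxy-4,6-bis(methoxymethoxy)-3-(3-methylbut-2-en-1-yl)phenyl]ethan-1-one | CC(=O)c1c(OCOC)cc(OCOC)c(CC=C(C)C)c1O | intermediate
20 | 2-acetyl-3,5-bis(methoxymethoxy)-6-(3-methylbut-2-en-1-yl)phenyl 8-(methoxymethoxy)-2,2-dimethyl-2H-chromene-6-carboxylate | CC(=O)c1c(OCOC)cc(OCOC)c(CC=C(C)C)c1OC(=O)c1cc(OCOC)c2c(c1)C=CC(C)(C)O2 | intermediate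
21 | 1-[2-hydroxy-4,6-bis(methoxymethoxy)-3-(3-methylbut-2-en-1-yl)phenyl]-3-[8-(methoxymethoxy)-2,2-dimethyl-2H-chromen-6-yl]propane-1,3-dione | O=C(CC(=O)c1cc(OCOC)c2c(c1)C=CC(C)(C)O2)c1c(OCOC)cc(OCOC)c(CC=C(C)C)c1O | intermediate
22 | 5,7-bis(methoxymethoxy)-2-[8-(methoxymethoxy)-2,2-dimethyl-2H-chromen-6-yl]-8-(3-methylbut-2-en-1-yl)-4H-chromen-4-one (not isolated) | CC(C)=CCc1c(OCOC)cc(OCOC)c2c(=O)cc(-c3cc(OCOC)c4c(c3)C=CC(C)(C)O4)oc12 | intermediate
23 | 5,7-dihydroxy-2-(8-hydroxy-2,2-dimethyl-2H-chromen-6-yl)-8-(3-methylbut-2-en-1-yl)-4H-chromen-4-one | CC(C)=CCc1c(O)cc(O)c2c(=O)cc(-c3cc(O)c4c(c3)C=CC(C)(C)O4)oc12 | target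

**Step count.** Total: 12 steps. Longest linear sequence: 10 steps (steps 1–7, then 10–12); the ring A branch is steps 8–9.

**Steps most likely to fail**

1. Step 4. The carbonyl oxygen may add to C5' instead of C4', reversing the orientation of the annulation, or fluoride may attack boron and divert the precursor before the aryne is trapped. The fallback uses known chemistry, sets out from 1 and returns at 12. Mono-iodination of 1 (NIS, 1.0 equiv, cat. TFA) would give methyl 4-hydroxy-3-iodobenzoate F1. O-Alkylation with 3-chloro-3-methylbut-1-yne (DBU, CuCl2 cat., MeCN, 0 °C) would give methyl 3-iodo-4-[(2-methylbut-3-yn-2-yl)oxy]benzoate F2. Heating in N,N-diethylaniline at 190 °C (aryl propargyl ether Claisen rearrangement, 1,5-hydrogen shift, oxa-6π closure) can only use the single free ortho position and would give methyl 8-iodo-2,2-dimethyl-2H-chromene-6-carboxylate F3. Miyaura borylation of F3 with 6 (PdCl2(dppf), KOAc, dioxane, 80 °C) would return to 12.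

2. Step 2. Butyllithium may add to the methyl ester, or both iodides may be exchanged, before the silyl shift is complete. The fallback replaces lithium by magnesium and delivers silicon from outside; it sets out from 2 and returns at 5. Compound 2 would be deprotonated with MeMgCl in THF containing LiCl (−30 °C) and one iodide exchanged with i-PrMgCl·LiCl, conditions under which an ester-bearing arylmagnesium is stable. Quenching with excess Me3SiCl would give methyl 3-iodo-5-(trimethylsilyl)-4-(trimethylsilyloxy)benzoate F4, and methanolysis of the silyl ether (MeOH, cat. K2CO3) would give methyl 4-hydroxy-3-iodo-5-(trimethylsilyl)benzoate F5. Triflation (Tf2O, pyridine, CH2Cl2, 0 °C) would then give 5.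

3. Step 12. Under the protic acid needed for acetal cleavage, the freed C7 hydroxyl may add across the neighbouring prenyl double bond (chroman formation), or the ring B chromene may be hydrated. The fallback changes the protecting group so that the last operation is neutral; it sets out from 13 and 18 and returns at 23. Compound 13 would be O-allylated (allyl bromide, K2CO3, acetone) to methyl 8-(allyloxy)-2,2-dimethyl-2H-chromene-6-carboxylate F6 and saponified (LiOH) to 8-(allyloxy)-2,2-dimethyl-2H-chromene-6-carboxylic acid F7. Compound 18 would be bis-O-allylated, with the site selectivity argued for step 9, to 1-[4,6-bis(allyloxy)-2-hydroxy-3-(3-methylbut-2-en-1-yl)phenyl]ethan-1-one F8. Steglich esterification would give aryl ester F9, and Baker–Venkataraman rearrangement (LiN(SiMe3)2) would give diketone F10. Catalytic p-TsOH in toluene at 60 °C would close the pyranone to tris(allyloxy)flavone F11 while every other phenol is still capped. Pd(PPh3)4 (zerovalent palladium) with morpholine in THF at rt would then remove the three allyl groups by π-allyl transfer and give 23.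

**Further compounds**
F1 | step 4 | methyl 4-hydroxy-3-iodobenzoate | COC(=O)c1ccc(O)c(I)c1
F2 | step 4 | methyl 3-iodo-4-[(2-methylbut-3-yn-2-yl)oxy]benzoate | COC(=O)c1ccc(OC(C)(C)C#C)c(I)c1
F3 | step 4 | methyl 8-iodo-2,2-dimethyl-2H-chromene-6-carboxylate | COC(=O)c1cc(I)c2c(c1)C=CC(C)(C)O2
F4 | step 2 | methyl 3-iodo-5-(trimethylsilyl)-4-(trimethylsilyloxy)benzoate | COC(=O)c1cc(I)c(O[Si](C)(C)C)c([Si](C)(C)C)c1
F5 | step 2 | methyl 4-hydroxy-3-iodo-5-(trimethylsilyl)benzoate | COC(=O)c1cc(I)c(O)c([Si](C)(C)C)c1
F6 | step 12 | methyl 8-(allyloxy)-2,2-dimethyl-2H-chromene-6-carboxylate | COC(=O)c1cc(OCC=C)c2c(c1)C=CC(C)(C)O2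
F7 | step 12 | 8-(allyloxy)-2,2-dimethyl-2H-chromene-6-carboxylic acid | OC(=O)c1cc(OCC=C)c2c(c1)C=CC(C)(C)O2
F8 | step 12 | 1-[4,6-bis(allyloxy)-2-hydroxy-3-(3-methylbut-2-en-1-yl)phenyl]ethan-1-one | CC(=O)c1c(OCC=C)cc(OCC=C)c(CC=C(C)C)c1O
F9 | step 12 | 2-acetyl-3,5-bis(allyloxy)-6-(3-methylbut-2-en-1-yl)phenyl 8-(allyloxy)-2,2-dimethyl-2H-chromene-6-carboxylate | CC(=O)c1c(OCC=C)cc(OCC=C)c(CC=C(C)C)c1OC(=O)c1cc(OCC=C)c2c(c1)C=CC(C)(C)O2
F10 | step 12 | 1-[4,6-bis(allyloxy)-2-hydroxy-3-(3-methylbut-2-en-1-yl)phenyl]-3-[8-(allyloxy)-2,2-dimethyl-2H-chromen-6-yl]propane-1,3-dione | O=C(CC(=O)c1cc(OCC=C)c2c(c1)C=CC(C)(C)O2)c1c(OCC=C)cc(OCC=C)c(CC=C(C)C)c1O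
F11 | step 12 | 5,7-bis(allyloxy)-2-[8-(allyloxy)-2,2-dimethyl-2H-chromen-6-yl]-8-(3-methylbut-2-en-1-yl)-4H-chromen-4-one | CC(C)=CCc1c(OCC=C)cc(OCC=C)c2c(=O)cc(-c3cc(OCC=C)c4c(c3)C=CC(C)(C)O4)oc12
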